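Slowness comes first: the flask holds 5.0 × 10⁻⁴ M of starting complex against Sunday's 7.5 × 10⁻⁴ M, so at equal equivalents of incoming ligand each exchange between two dissolved partners starts slower by a factor 1.50.

| flask | starting complex | incoming ligand | protic impurity | remark | time |
|---|---|---|---|---|---|
| Sunday's | 7.5 × 10⁻⁴ M (fed, over 12 s) | 0.70 equiv | 0.15 mM | run made earlier |  |
| flask | 5.0 × 10⁻⁴ M (fed, over 12 s) | 0.700 equiv | 0.150 mM |  | 15 min |

Sunday's run (percent of the starting complex charged)

| time / min | complex with two exchanged / % | starting complex / % |
|---|---|---|
| 0.250 | 1.4 | 91.5 |
| 0.500 | 7.9 | 82.6 |
| 1.33 | 16.0 | 73.0 |
| 3.00 | 15.7 | 70.2 |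

(readings scatter by 0.5 percentage points)

- candidate steps: complex with two exchanged -> over-reaction product; protic impurity + incoming ligand -> quenched reagent; complex with one exchanged + incoming ligand -> leaving ligand + complex with two exchanged; complex with two exchanged + incoming ligand -> leaving ligand + complex with three exchanged; starting complex + incoming ligand -> leaving ligand + complex with one exchanged
- no earlier run changes the charge of incoming ligand; that part of a forecast is a guess

- the moment within 15 min at which there is most complex with two exchanged
- the amount of complex with two exchanged, in percent of the starting complex charged, at that time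

Take the settings in turn. The feed lasts 12 s, short beside the minutes of reaction, and by hand it should not matter; it doesn't. The lower concentration stretches the clock: Sunday's complex with two exchanged read level from 1.33 min to 3.00 min, so I expect the flask's top between 2.00 min and 4.50 min. The protic impurity stays at 0.150 mM, a larger share of this flask's charge. If I assume that each protic impurity takes one incoming ligand and that this quench runs to completion, the net ligand n, the equivalents then left for the complexes, is 0.500 on Sunday and 0.400 in the flask. Dividing gain of product by use of ligand removes time, which gives the yield per net ligand Y, the plateau amount of complex with two exchanged divided by n: Sunday's reading gives 0.320, so I reckon 12.8% for the flask.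

The forecast, a different reckoning, gives 12.3% (range 10.5% to 14.2%) at 2.5 min (range 1.6 min to 4.5 min), arguing that “The lower concentration slows things, so the peak comes when ligand is nearly gone”.

The flask gives 14.4% at 2.90 min.

    complex with two exchanged → over-reaction product (k = 8.40 × 10⁻⁴ s⁻¹)
    protic impurity + incoming ligand → quenched reagent (k = 74.0 M⁻¹ s⁻¹)
    complex with one exchanged + incoming ligand → leaving ligand + complex with two exchanged (k = 180 M⁻¹ s⁻¹)
    complex with two exchanged + incoming ligand → leaving ligand + complex with three exchanged (k = 21.0 M⁻¹ s⁻¹)
    starting complex + incoming ligand → leaving ligand + complex with one exchanged (k = 21.0 M⁻¹ s⁻¹)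

At 0.578 min in the flask, starting complex uses incoming ligand 1.6 times as fast as protic impurity does. At 15.0 min the flask has 0% of its incoming ligand left and 28% of its protic impurity still unquenched. With 1.08 × 10⁻⁴ M of quenched reagent at that time, the complexes in the flask had received 0.483 equiv of incoming ligand, not the 0.400 of the assumed complete quench. With 1.20 equiv of incoming ligand, Sunday's Y predicts 28.8%, and that neighbouring flask gives 25.7%.

The earlier runs and the new flask stem from a simulated flask for an exercise, noise included.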